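**Retrosynthetic overview**
1. Ring D (the C-3 lactone) is made last: Fukuyama coupling of a C-3 thioester with a β-zincio ester gives a γ-keto ester, and Felkin–Anh reduction then lactonises it. The C-20 methyl centre of the zinc reagent comes from a lipase (hydrolase) desymmetrisation of an achiral diester.
2. Ring B (pyrrolidine) and then ring A (azepane) close in one operation from an amino mesylate/chloride: SN2 with inversion at C-9a, then N-alkylation at C-5. The amine is an (S)-α-amino ester set by Rh–DuPhos hydrogenation of a dehydroamino ester (HWE on a C-2 aldehyde).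
3. The C-9a carbinol comes from catalyst-controlled allylboration of the C-9a aldehyde, and ozonolysis of the allyl group gives the C-2 aldehyde.
4. Ring C (side-chain lactone) is formed first: allylboration at C-11, hydroboration, oxidative lactonisation, then trans-selective enolate methylation.
5. C-9 and C-10 come from an organocatalytic Michael addition of 6-chlorohexanal to (E)-1-nitrobut-1-ene; the nitro group becomes the C-11 aldehyde (Nef). Ring order: C, then B, then A, then D.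

Labels: C-1 to C-3, N-4, C-5 to C-9 and C-9a are the pyrrolo[1,2-a]azepine positions. C-10 is the side-chain CH(Et); C-11/C-13 and C-18/C-20 are the carbinol and methyl-bearing carbons of rings C and D.
Assumption: the target is (3S,9R,9aS,10R,11R,13S,18S,20S) as drawn; the commercial phosphonate 26 is a racemate whose only stereocentre becomes sp2 in step 15, so it imports no stereochemical information.

**Route**

Step 1
Reactants: 1 6-chlorohexan-1-ol
Product: 2 6-chlorohexanal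
Conditions: TEMPO (10 mol %), PhI(OAc)2 (1.1 equiv), CH2Cl2, rt
Reagents that add atoms: none
Why: The TEMPO/PhI(OAc)2 alcohol oxidation stops at the aldehyde and leaves the primary chloride untouched.

Step 2
Reactants: 3 propanal; 4 nitromethane
Product: 5 1-nitrobutan-2-ol (racemic)
Conditions: KOt-Bu (5 mol %), THF/t-BuOH, 0 °C, 4 in excess
Reagents that add atoms: none
Why: Henry (nitroaldol) addition; the racemic carbinol centre is removed in the next step.

Step 3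
Reactants: 5 1-nitrobutan-2-ol (racemic)
Product: 7 (E)-1-nitrobut-1-ene, via 1-nitrobutan-2-yl methanesulfonate 6 (not isolated)
Conditions: MsCl, Et3N (2.2 equiv), CH2Cl2, 0 °C
Reagents that add atoms: none
Why: O-mesylation followed by E1cB elimination gives the conjugated (E)-nitroalkene.

Step 4
Reactants: 2 6-chlorohexanal; 7 (E)-1-nitrobut-1-ene
Product: 8 (2R)-6-chloro-2-[(2R)-1-nitrobutan-2-yl]hexanal
Conditions: (S)-α,α-diphenylprolinol trimethylsilyl ether (10 mol %), 4-nitrophenol (10 mol %), toluene, 0 °C → rt, 2 (1.5 equiv)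
Reagents that add atoms: none
Why: Hayashi–Jørgensen enamine Michael addition in which the anti-enamine of the (S)-catalyst adds from its unshielded face through the acyclic synclinal transition state, setting C-9 and C-10 (syn, 2R,3R) as the first stereocentres by asymmetric organocatalysis.

Step 5
Reactants: 8 (2R)-6-chloro-2-[(2R)-1-nitrobutan-2-yl]hexanal
Product: 9 2-[(5R,6R)-1-chloro-6-(nitromethyl)octan-5-yl]-1,3-dioxolane
Conditions: TMSOCH2CH2OTMS, TMSOTf (5 mol %), CH2Cl2, −78 °C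
Reagents that add atoms: 1,2-bis(trimethylsilyloxy)ethane, C[Si](C)(C)OCCO[Si](C)(C)C
Why: Noyori acetalisation under aprotic low-temperature conditions masks the epimerisable C-9a aldehyde as a dioxolane that does not transacetalise with the later C-11 hydroxyl.

Step 6
Reactants: 9 2-[(5R,6R)-1-chloro-6-(nitromethyl)octan-5-yl]-1,3-dioxolane
Product: 11 (2R,3R)-7-chloro-3-(1,3-dioxolan-2-yl)-2-ethylheptanal, via sodium nitronate 10 (not isolated)
Conditions: NaOMe (1.0 equiv), MeOH, 0 °C; O3, −78 °C; N2 purge, pH 7 buffer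
Reagents that add atoms: ozone, [O-][O+]=O
Why: Nef reaction in its ozonolytic form cleaves the nitronate C=N bond to the C-11 aldehyde at −78 °C with no excess base, so the adjacent C-10 centre is kept.

Step 7
Reactants: 11 (2R,3R)-7-chloro-3-(1,3-dioxolan-2-yl)-2-ethylheptanal
Product: 13 (4R,5R,6R)-10-chloro-6-(1,3-dioxolan-2-yl)-5-ethyldec-1-en-4-ol, via pinacol borate 12 (not isolated)
Conditions: allyl-B(pin) (1.3 equiv), (R)-TRIP [BINOL phosphoric acid with 3,3′-(2,4,6-i-Pr3C6H2) groups] (5 mol %), 4 Å MS, toluene, −30 °C; aqueous work-up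
Reagents that add atoms: allylboronic acid pinacol ester, C=CCB1OC(C)(C)C(C)(C)O1
Why: Chiral phosphoric acid-catalysed allylboration through a chair six-membered transition state delivers allyl to the Re face, which is also the Felkin–Anh face of this α-branched aldehyde (matched case), setting C-11 as R.

Step 8
Reactants: 13 (4R,5R,6R)-10-chloro-6-(1,3-dioxolan-2-yl)-5-ethyldec-1-en-4-ol
Product: 15 (4R,5R,6R)-10-chloro-6-(1,3-dioxolan-2-yl)-5-ethyldecane-1,4-diol, via bis(9-BBN) adduct 14 (not isolated)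
Conditions: 9-BBN (2.5 equiv), THF, 0 °C → rt; NaOH, H2O2, 0 °C
Reagents that add atoms: hydrogen peroxide, OO
Why: Anti-Markovnikov hydroboration–oxidation of the terminal alkene gives the primary alcohol of a 1,4-diol.

Step 9
Reactants: 15 (4R,5R,6R)-10-chloro-6-(1,3-dioxolan-2-yl)-5-ethyldecane-1,4-diol
Product: 17 (5R)-5-[(3R,4R)-8-chloro-4-(1,3-dioxolan-2-yl)octan-3-yl]oxolan-2-one, via lactol 16 (not isolated)
Conditions: TEMPO (20 mol %), PhI(OAc)2 (2.5 equiv), CH2Cl2, rt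
Reagents that add atoms: none
Why: Oxidative lactonisation (primary alcohol to aldehyde, lactol, then lactone) closes ring C without touching the secondary centre.

Step 10
Reactants: 17 (5R)-5-[(3R,4R)-8-chloro-4-(1,3-dioxolan-2-yl)octan-3-yl]oxolan-2-one
Product: 19 (3S,5R)-5-[(3R,4R)-8-chloro-4-(1,3-dioxolan-2-yl)octan-3-yl]-3-methyloxolan-2-one, via lithium enolate 18 (not isolated)
Conditions: LiN(i-Pr)2 (1.1 equiv), THF, −78 °C; MeI (3 equiv), −78 °C
Reagents that add atoms: iodomethane, CI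
Why: Lactone enolate alkylation takes place on the face opposite the bulky C-5 substituent, giving the 3,5-trans lactone and setting C-13 as S.

Step 11
Reactants: 19 (3S,5R)-5-[(3R,4R)-8-chloro-4-(1,3-dioxolan-2-yl)octan-3-yl]-3-methyloxolan-2-one
Product: 20 (2R)-6-chloro-2-{(1R)-1-[(2R,4S)-4-methyl-5-oxooxolan-2-yl]propyl}hexanal
Conditions: 2 M HCl, THF, 40 °C
Reagents that add atoms: water, O
Why: Acid hydrolysis of the dioxolane frees the C-9a aldehyde, while the γ-lactone (stable to dilute acid) and the chloride are unaffected.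

Step 12
Reactants: 20 (2R)-6-chloro-2-{(1R)-1-[(2R,4S)-4-methyl-5-oxooxolan-2-yl]propyl}hexanal
Product: 22 (3S,5R)-5-[(3R,4R,5R)-4-(4-chlorobutyl)-5-hydroxyoct-7-en-3-yl]-3-methyloxolan-2-one, via pinacol borate 21 (not isolated)
Conditions: allyl-B(pin) (1.3 equiv), (R)-TRIP (5 mol %), 4 Å MS, toluene, −30 °C; aqueous work-up
Reagents that add atoms: allylboronic acid pinacol ester, C=CCB1OC(C)(C)C(C)(C)O1
Why: The same phosphoric acid-catalysed allylboration attacks the Re (Felkin–Anh, matched) face and gives the 9aR carbinol, the configuration opposite to the C–N bond that is made later by SN2 inversion.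

Step 13
Reactants: 22 (3S,5R)-5-[(3R,4R,5R)-4-(4-chlorobutyl)-5-hydroxyoct-7-en-3-yl]-3-methyloxolan-2-one
Product: 23 (3S,5R)-5-[(3R,4R,5R)-5-{[tert-butyl(dimethyl)silyl]oxy}-4-(4-chlorobutyl)oct-7-en-3-yl]-3-methyloxolan-2-one
Conditions: TBSOTf, 2,6-lutidine, CH2Cl2, −78 → 0 °C
Reagents that add atoms: tert-butyldimethylsilyl trifluoromethanesulfonate, CC(C)(C)[Si](C)(C)OS(=O)(=O)C(F)(F)F
Why: Silylation of the hindered secondary alcohol prevents β-elimination and lactol formation once the C-2 aldehyde is unveiled.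

Step 14
Reactants: 23 (3S,5R)-5-[(3R,4R,5R)-5-{[tert-butyl(dimethyl)silyl]oxy}-4-(4-chlorobutyl)oct-7-en-3-yl]-3-methyloxolan-2-one
Product: 25 (3R,4R)-3-{[tert-butyl(dimethyl)silyl]oxy}-8-chloro-4-{(1R)-1-[(2R,4S)-4-methyl-5-oxooxolan-2-yl]propyl}octanal, via ozonide 24 (not isolated)
Conditions: O3, CH2Cl2, −78 °C; PPh3, −78 °C → rt
Reagents that add atoms: ozone, [O-][O+]=O
Why: Ozonolysis with reductive work-up cuts the vinyl group to the C-2 aldehyde.

Step 15
Reactants: 25 (3R,4R)-3-{[tert-butyl(dimethyl)silyl]oxy}-8-chloro-4-{(1R)-1-[(2R,4S)-4-methyl-5-oxooxolan-2-yl]propyl}octanal; 26 methyl 2-[(tert-butoxycarbonyl)amino]-2-(dimethoxyphosphoryl)acetate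
Product: 27 methyl (2Z,5R,6R)-2-[(tert-butoxycarbonyl)amino]-5-{[tert-butyl(dimethyl)silyl]oxy}-10-chloro-6-{(1R)-1-[(2R,4S)-4-methyl-5-oxooxolan-2-yl]propyl}dec-2-enoate
Conditions: 1,1,3,3-tetramethylguanidine (1.1 equiv), THF, −78 °C → rt
Reagents that add atoms: none
Why: Horner–Wadsworth–Emmons olefination with the Schmidt phosphonoglycinate gives the (Z)-dehydroamino ester that brings in N-4, C-3 and C-18.

Step 16
Reactants: 27 methyl (2Z,5R,6R)-2-[(tert-butoxycarbonyl)amino]-5-{[tert-butyl(dimethyl)silyl]oxy}-10-chloro-6-{(1R)-1-[(2R,4S)-4-methyl-5-oxooxolan-2-yl]propyl}dec-2-enoate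
Product: 28 methyl (2S,5R,6R)-2-[(tert-butoxycarbonyl)amino]-5-{[tert-butyl(dimethyl)silyl]oxy}-10-chloro-6-{(1R)-1-[(2R,4S)-4-methyl-5-oxooxolan-2-yl]propyl}decanoate
Conditions: [Rh(cod)((S,S)-Et-DuPhos)]OTf (1 mol %), H2 (5 bar), MeOH, rt
Reagents that add atoms: none
Why: Rh–DuPhos asymmetric hydrogenation of the chelating enamide sets C-3 as S under catalyst control, independent of the remote centres.

Step 17
Reactants: 28 methyl (2S,5R,6R)-2-[(tert-butoxycarbonyl)amino]-5-{[tert-butyl(dimethyl)silyl]oxy}-10-chloro-6-{(1R)-1-[(2R,4S)-4-methyl-5-oxooxolan-2-yl]propyl}decanoate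
Product: 29 methyl (2S,5R,6R)-2-[(tert-butoxycarbonyl)amino]-10-chloro-5-hydroxy-6-{(1R)-1-[(2R,4S)-4-methyl-5-oxooxolan-2-yl]propyl}decanoate
Conditions: HF·pyridine, pyridine, THF, 0 °C → rt
Reagents that add atoms: none
Why: Fluoride-driven desilylation frees the C-9a hydroxyl under conditions that spare the Boc group, ester and lactone.

Step 18
Reactants: 29 methyl (2S,5R,6R)-2-[(tert-butoxycarbonyl)amino]-10-chloro-5-hydroxy-6-{(1R)-1-[(2R,4S)-4-methyl-5-oxooxolan-2-yl]propyl}decanoate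
Product: 30 methyl (2S,5R,6R)-2-[(tert-butoxycarbonyl)amino]-10-chloro-5-[(methanesulfonyl)oxy]-6-{(1R)-1-[(2R,4S)-4-methyl-5-oxooxolan-2-yl]propyl}decanoate
Conditions: MsCl, Et3N, CH2Cl2, 0 °C
Reagents that add atoms: methanesulfonyl chloride, CS(=O)(=O)Cl
Why: O-sulfonylation turns the 9a-hydroxyl into a leaving group with retention at carbon.

Step 19
Reactants: 30 methyl (2S,5R,6R)-2-[(tert-butoxycarbonyl)amino]-10-chloro-5-[(methanesulfonyl)oxy]-6-{(1R)-1-[(2R,4S)-4-methyl-5-oxooxolan-2-yl]propyl}decanoate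
Product: 33 methyl (3S,9R,9aS)-9-{(1R)-1-[(2R,4S)-4-methyl-5-oxooxolan-2-yl]propyl}octahydro-1H-pyrrolo[1,2-a]azepine-3-carboxylate, via ammonium trifluoroacetate 31 (not isolated), via chloroalkyl pyrrolidine 32 (not isolated)
Conditions: CF3CO2H, CH2Cl2, 0 °C; evaporate; K2CO3, MeCN (0.01 M), 55 °C; then NaI (20 mol %), 80 °C
Reagents that add atoms: none
Why: Boc removal, then 5-exo-tet SN2 displacement of the mesylate with inversion (9aS, 2,5-trans pyrrolidine, ring B), then Finkelstein-assisted 7-exo-tet N-alkylation by the chloride (ring A); iodide is added only after the first closure so that C-9a is inverted exactly once.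

Step 20
Reactants: 33 methyl (3S,9R,9aS)-9-{(1R)-1-[(2R,4S)-4-methyl-5-oxooxolan-2-yl]propyl}octahydro-1H-pyrrolo[1,2-a]azepine-3-carboxylate
Product: 35 (3S,9R,9aS)-9-{(1R)-1-[(2R,4S)-4-methyl-5-oxooxolan-2-yl]propyl}octahydro-1H-pyrrolo[1,2-a]azepine-3-carboxylic acid, via dilithium hydroxy dicarboxylate 34 (not isolated)
Conditions: LiOH·H2O (3 equiv), THF/H2O, 0 °C → rt; 1 M HCl to pH 2, rt; then pH 6, CHCl3/i-PrOH extraction
Reagents that add atoms: lithium hydroxide, [Li+].[OH-]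
Why: Saponification cleaves the methyl ester and transiently opens ring C, and acidification re-closes the γ-lactone, so only the C-3 carboxyl ends up free.

Step 21
Reactants: 35 (3S,9R,9aS)-9-{(1R)-1-[(2R,4S)-4-methyl-5-oxooxolan-2-yl]propyl}octahydro-1H-pyrrolo[1,2-a]azepine-3-carboxylic acid
Product: 37 S-ethyl (3S,9R,9aS)-9-{(1R)-1-[(2R,4S)-4-methyl-5-oxooxolan-2-yl]propyl}octahydro-1H-pyrrolo[1,2-a]azepine-3-carbothioate, via benzotriazolyl ester 36 (not isolated)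
Conditions: DCC, HOBt, CH2Cl2, 0 °C; EtSH, rt
Reagents that add atoms: ethanethiol, CCS
Why: Carbodiimide activation through the HOBt active ester and thiolysis gives the thioester needed for a ketone synthesis that tolerates ring C.

Step 22
Reactants: 38 2-methylpropane-1,3-diol
Product: 39 2-methylpropane-1,3-diyl dibutanoate
Conditions: (n-PrCO)2O (2.4 equiv), Et3N, DMAP (5 mol %), CH2Cl2, rt
Reagents that add atoms: butanoic anhydride, CCCC(=O)OC(=O)CCC
Why: Exhaustive acylation gives the achiral, prochiral diester substrate for the enzyme.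

Step 23
Reactants: 39 2-methylpropane-1,3-diyl dibutanoate
Product: 40 (2R)-3-hydroxy-2-methylpropyl butanoate
Conditions: lipase from Pseudomonas fluorescens (Amano lipase AK), KH2PO4/K2HPO4 buffer pH 7.0, rt, NaOH (1 M, pH-stat, 1.05 equiv)
Reagents that add atoms: none
Why: Enzymatic desymmetrisation in which the lipase (a serine hydrolase) hydrolyses only the pro-S ester arm, creating the centre that becomes C-20, while over-hydrolysis of the minor enantiomer to 38 raises the ee; the same lipase in acylation mode gives the antipode.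

Step 24
Reactants: 40 (2R)-3-hydroxy-2-methylpropyl butanoate
Product: 42 (2S)-3-(butanoyloxy)-2-methylpropanoic acid, via aldehyde 41 (not isolated)
Conditions: TEMPO (7 mol %), NaClO2 (2 equiv), NaOCl (2 mol %), MeCN/NaH2PO4–Na2HPO4 buffer pH 6.7, 35 °C
Reagents that add atoms: sodium chlorite, [Na+].[O-]Cl=O
Why: TEMPO/chlorite oxidation takes the primary alcohol to the acid at near-neutral pH, so the α-centre is not epimerised and no β-elimination occurs.

Step 25
Reactants: 42 (2S)-3-(butanoyloxy)-2-methylpropanoic acid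
Product: 44 methyl (2S)-3-hydroxy-2-methylpropanoate, via butanoyloxy methyl ester 43 (not isolated)
Conditions: H2SO4 (5 mol %), MeOH, reflux
Reagents that add atoms: methanol, CO
Why: Fischer esterification and acid-catalysed transesterification of the butanoate give the hydroxy ester without base, which avoids β-elimination.

Step 26
Reactants: 44 methyl (2S)-3-hydroxy-2-methylpropanoate
Product: 45 methyl (2R)-3-iodo-2-methylpropanoate
Conditions: I2, PPh3, imidazole, CH2Cl2, 0 °C → rt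
Reagents that add atoms: iodine, II
Why: Appel-type (Garegg–Samuelsson) iodination at the primary carbon leaves the adjacent stereocentre untouched (the descriptor changes only by priority).

Step 27
Reactants: 37 S-ethyl (3S,9R,9aS)-9-{(1R)-1-[(2R,4S)-4-methyl-5-oxooxolan-2-yl]propyl}octahydro-1H-pyrrolo[1,2-a]azepine-3-carbothioate; 45 methyl (2R)-3-iodo-2-methylpropanoate
Product: 47 methyl (2S)-2-methyl-4-oxo-4-[(3S,9R,9aS)-9-{(1R)-1-[(2R,4S)-4-methyl-5-oxooxolan-2-yl]propyl}octahydro-1H-pyrrolo[1,2-a]azepin-3-yl]butanoate, via alkylzinc iodide 46 (not isolated)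
Conditions: 45 (2 equiv), Zn dust (4 equiv), I2 (5 mol %), DMA, rt; then 37, PdCl2(PPh3)2 (10 mol %), toluene, rt; aq. NH4Cl
Reagents that add atoms: none
Why: Fukuyama coupling of the thioester with the configurationally stable β-zincio ester gives the ketone without over-addition and without attack on ring C or the ester.

Step 28
Reactants: 47 methyl (2S)-2-methyl-4-oxo-4-[(3S,9R,9aS)-9-{(1R)-1-[(2R,4S)-4-methyl-5-oxooxolan-2-yl]propyl}octahydro-1H-pyrrolo[1,2-a]azepin-3-yl]butanoate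
Product: 49 (3S,5S)-3-methyl-5-[(3S,9R,9aS)-9-{(1R)-1-[(2R,4S)-4-methyl-5-oxooxolan-2-yl]propyl}octahydro-1H-pyrrolo[1,2-a]azepin-3-yl]oxolan-2-one, via hydroxy ester 48 (not isolated)
Conditions: LiBH(s-Bu)3 (1.2 equiv), THF, −78 °C; AcOH, −78 °C; then PPTS (10 mol %), CH2Cl2, rt
Reagents that add atoms: none
Why: Felkin–Anh reduction of the α-amino ketone, with the bulky hydride attacking anti to the C-3–N bond, sets C-18 as S, and the γ-hydroxy ester lactonises to ring D, whose cis methyl centre C-20 was fixed by the enzyme.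

**Compound list**
1 | 6-chlorohexan-1-ol | OCCCCCCCl | starting material
2 | 6-chlorohexanal | O=CCCCCCCl | intermediate
3 | propanal | CCC=O | starting material
4 | nitromethane | C[N+](=O)[O-] | starting material
5 | 1-nitrobutan-2-ol (racemic) | CCC(O)C[N+](=O)[O-] | intermediate
6 | 1-nitrobutan-2-yl methanesulfonate | CCC(OS(C)(=O)=O)C[N+](=O)[O-] | intermediate
7 | (E)-1-nitrobut-1-ene | CC/C=C/[N+](=O)[O-] | intermediate
8 | (2R)-6-chloro-2-[(2R)-1-nitrobutan-2-yl]hexanal | CC[C@H]([C@H](C=O)CCCCCl)C[N+](=O)[O-] | intermediate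
9 | 2-[(5R,6R)-1-chloro-6-(nitromethyl)octan-5-yl]-1,3-dioxolane | CC[C@H]([C@H](C1OCCO1)CCCCCl)C[N+](=O)[O-] | intermediate
10 | sodium nitronate of 9 | CC[C@H]([C@H](C1OCCO1)CCCCCl)C=[N+]([O-])[O-].[Na+] | intermediate
11 | (2R,3R)-7-chloro-3-(1,3-dioxolan-2-yl)-2-ethylheptanal | CC[C@H]([C@H](C1OCCO1)CCCCCl)C=O | intermediate
12 | pinacol borate (O-Bpin ester) of 13 | CC[C@H]([C@H](C1OCCO1)CCCCCl)[C@H](OB1OC(C)(C)C(C)(C)O1)CC=C | intermediate
13 | (4R,5R,6R)-10-chloro-6-(1,3-dioxolan-2-yl)-5-ethyldec-1-en-4-ol | CC[C@H]([C@H](C1OCCO1)CCCCCl)[C@H](O)CC=C | intermediate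
14 | bis(9-BBN) adduct of 13 (O-4 borinate, C-1 borane) | CC[C@H]([C@H](C1OCCO1)CCCCCl)[C@H](OB1C2CCCC1CCC2)CCCB1C2CCCC1CCC2 | intermediate
15 | (4R,5R,6R)-10-chloro-6-(1,3-dioxolan-2-yl)-5-ethyldecane-1,4-diol | CC[C@H]([C@H](C1OCCO1)CCCCCl)[C@H](O)CCCO | intermediate
16 | lactol: (5R)-5-[(3R,4R)-8-chloro-4-(1,3-dioxolan-2-yl)octan-3-yl]oxolan-2-ol | CC[C@H]([C@H](C1OCCO1)CCCCCl)[C@H]1CCC(O)O1 | intermediate
17 | (5R)-5-[(3R,4R)-8-chloro-4-(1,3-dioxolan-2-yl)octan-3-yl]oxolan-2-one | CC[C@H]([C@H](C1OCCO1)CCCCCl)[C@H]1CCC(=O)O1 | intermediate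
18 | lithium enolate of 17 | CC[C@H]([C@H](C1OCCO1)CCCCCl)[C@H]1CC=C(O[Li])O1 | intermediate
19 | (3S,5R)-5-[(3R,4R)-8-chloro-4-(1,3-dioxolan-2-yl)octan-3-yl]-3-methyloxolan-2-one | CC[C@H]([C@H](C1OCCO1)CCCCCl)[C@H]1C[C@H](C)C(=O)O1 | intermediate
20 | (2R)-6-chloro-2-{(1R)-1-[(2R,4S)-4-methyl-5-oxooxolan-2-yl]propyl}hexanal | CC[C@H]([C@H](C=O)CCCCCl)[C@H]1C[C@H](C)C(=O)O1 | intermediate
21 | pinacol borate (O-Bpin ester) of 22 | CC[C@H]([C@H]([C@H](OB1OC(C)(C)C(C)(C)O1)CC=C)CCCCCl)[C@H]1C[C@H](C)C(=O)O1 | intermediate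
22 | (3S,5R)-5-[(3R,4R,5R)-4-(4-chlorobutyl)-5-hydroxyoct-7-en-3-yl]-3-methyloxolan-2-one | CC[C@H]([C@H]([C@H](O)CC=C)CCCCCl)[C@H]1C[C@H](C)C(=O)O1 | intermediate
23 | (3S,5R)-5-[(3R,4R,5R)-5-{[tert-butyl(dimethyl)silyl]oxy}-4-(4-chlorobutyl)oct-7-en-3-yl]-3-methyloxolan-2-one | CC[C@H]([C@H]([C@H](O[Si](C)(C)C(C)(C)C)CC=C)CCCCCl)[C@H]1C[C@H](C)C(=O)O1 | intermediate
24 | ozonide (1,2,4-trioxolane) of 23 | CC[C@H]([C@H]([C@H](O[Si](C)(C)C(C)(C)C)CC1OCOO1)CCCCCl)[C@H]1C[C@H](C)C(=O)O1 | intermediate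
25 | (3R,4R)-3-{[tert-butyl(dimethyl)silyl]oxy}-8-chloro-4-{(1R)-1-[(2R,4S)-4-methyl-5-oxooxolan-2-yl]propyl}octanal | CC[C@H]([C@H]([C@H](O[Si](C)(C)C(C)(C)C)CC=O)CCCCCl)[C@H]1C[C@H](C)C(=O)O1 | intermediate
26 | methyl 2-[(tert-butoxycarbonyl)amino]-2-(dimethoxyphosphoryl)acetate (racemic) | COC(=O)C(NC(=O)OC(C)(C)C)P(=O)(OC)OC | starting material
27 | methyl (2Z,5R,6R)-2-[(tert-butoxycarbonyl)amino]-5-{[tert-butyl(dimethyl)silyl]oxy}-10-chloro-6-{(1R)-1-[(2R,4S)-4-methyl-5-oxooxolan-2-yl]propyl}dec-2-enoate | CC[C@H]([C@H]([C@H](O[Si](C)(C)C(C)(C)C)C/C=C(\NC(=O)OC(C)(C)C)C(=O)OC)CCCCCl)[C@H]1C[C@H](C)C(=O)O1 | intermediate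
28 | methyl (2S,5R,6R)-2-[(tert-butoxycarbonyl)amino]-5-{[tert-butyl(dimethyl)silyl]oxy}-10-chloro-6-{(1R)-1-[(2R,4S)-4-methyl-5-oxooxolan-2-yl]propyl}decanoate | CC[C@H]([C@H]([C@H](O[Si](C)(C)C(C)(C)C)CC[C@H](NC(=O)OC(C)(C)C)C(=O)OC)CCCCCl)[C@H]1C[C@H](C)C(=O)O1 | intermediate
29 | methyl (2S,5R,6R)-2-[(tert-butoxycarbonyl)amino]-10-chloro-5-hydroxy-6-{(1R)-1-[(2R,4S)-4-methyl-5-oxooxolan-2-yl]propyl}decanoate | CC[C@H]([C@H]([C@H](O)CC[C@H](NC(=O)OC(C)(C)C)C(=O)OC)CCCCCl)[C@H]1C[C@H](C)C(=O)O1 | intermediate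
30 | methyl (2S,5R,6R)-2-[(tert-butoxycarbonyl)amino]-10-chloro-5-[(methanesulfonyl)oxy]-6-{(1R)-1-[(2R,4S)-4-methyl-5-oxooxolan-2-yl]propyl}decanoate | CC[C@H]([C@H]([C@H](OS(C)(=O)=O)CC[C@H](NC(=O)OC(C)(C)C)C(=O)OC)CCCCCl)[C@H]1C[C@H](C)C(=O)O1 | intermediate
31 | ammonium trifluoroacetate of the Boc-free amino mesylate | CC[C@H]([C@H]([C@H](OS(C)(=O)=O)CC[C@H]([NH3+])C(=O)OC)CCCCCl)[C@H]1C[C@H](C)C(=O)O1.[O-]C(=O)C(F)(F)F | intermediate
32 | methyl (2S,5S)-5-{(5R,6R)-1-chloro-6-[(2R,4S)-4-methyl-5-oxooxolan-2-yl]octan-5-yl}pyrrolidine-2-carboxylate | CC[C@H]([C@H]([C@@H]1CC[C@H](N1)C(=O)OC)CCCCCl)[C@H]1C[C@H](C)C(=O)O1 | intermediate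
33 | methyl (3S,9R,9aS)-9-{(1R)-1-[(2R,4S)-4-methyl-5-oxooxolan-2-yl]propyl}octahydro-1H-pyrrolo[1,2-a]azepine-3-carboxylate | CC[C@H]([C@H]1CCCCN2[C@H]1CC[C@H]2C(=O)OC)[C@H]1C[C@H](C)C(=O)O1 | intermediate
34 | dilithium (3S,9R,9aS)-9-[(3R,4R,6S)-6-carboxylato-4-hydroxyheptan-3-yl]octahydro-1H-pyrrolo[1,2-a]azepine-3-carboxylate | CC[C@H]([C@H]1CCCCN2[C@H]1CC[C@H]2C(=O)[O-])[C@H](O)C[C@H](C)C(=O)[O-].[Li+].[Li+] | intermediate
35 | (3S,9R,9aS)-9-{(1R)-1-[(2R,4S)-4-methyl-5-oxooxolan-2-yl]propyl}octahydro-1H-pyrrolo[1,2-a]azepine-3-carboxylic acid | CC[C@H]([C@H]1CCCCN2[C@H]1CC[C@H]2C(=O)O)[C@H]1C[C@H](C)C(=O)O1 | intermediate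
36 | 1H-benzotriazol-1-yl ester of 35 | CC[C@H]([C@H]1CCCCN2[C@H]1CC[C@H]2C(=O)On1nnc2ccccc12)[C@H]1C[C@H](C)C(=O)O1 | intermediate
37 | S-ethyl (3S,9R,9aS)-9-{(1R)-1-[(2R,4S)-4-methyl-5-oxooxolan-2-yl]propyl}octahydro-1H-pyrrolo[1,2-a]azepine-3-carbothioate | CC[C@H]([C@H]1CCCCN2[C@H]1CC[C@H]2C(=O)SCC)[C@H]1C[C@H](C)C(=O)O1 | intermediate
38 | 2-methylpropane-1,3-diol | CC(CO)CO | starting material
39 | 2-methylpropane-1,3-diyl dibutanoate | CCCC(=O)OCC(C)COC(=O)CCC | intermediate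
40 | (2R)-3-hydroxy-2-methylpropyl butanoate | CCCC(=O)OC[C@H](C)CO | intermediate
41 | (2S)-2-methyl-3-oxopropyl butanoate | CCCC(=O)OC[C@H](C)C=O | intermediate
42 | (2S)-3-(butanoyloxy)-2-methylpropanoic acid | CCCC(=O)OC[C@H](C)C(=O)O | intermediate
43 | methyl (2S)-3-(butanoyloxy)-2-methylpropanoate | CCCC(=O)OC[C@H](C)C(=O)OC | intermediate
44 | methyl (2S)-3-hydroxy-2-methylpropanoate | OC[C@H](C)C(=O)OC | intermediate
45 | methyl (2R)-3-iodo-2-methylpropanoate | IC[C@H](C)C(=O)OC | intermediate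
46 | [(2R)-3-methoxy-2-methyl-3-oxopropyl]zinc iodide | I[Zn]C[C@H](C)C(=O)OC | intermediate
47 | methyl (2S)-2-methyl-4-oxo-4-[(3S,9R,9aS)-9-{(1R)-1-[(2R,4S)-4-methyl-5-oxooxolan-2-yl]propyl}octahydro-1H-pyrrolo[1,2-a]azepin-3-yl]butanoate | CC[C@H]([C@H]1CCCCN2[C@H]1CC[C@H]2C(=O)C[C@H](C)C(=O)OC)[C@H]1C[C@H](C)C(=O)O1 | intermediate
48 | methyl (2S,4S)-4-hydroxy-2-methyl-4-[(3S,9R,9aS)-9-{(1R)-1-[(2R,4S)-4-methyl-5-oxooxolan-2-yl]propyl}octahydro-1H-pyrrolo[1,2-a]azepin-3-yl]butanoate | CC[C@H]([C@H]1CCCCN2[C@H]1CC[C@H]2[C@@H](O)C[C@H](C)C(=O)OC)[C@H]1C[C@H](C)C(=O)O1 | intermediate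
49 | (3S,5S)-3-methyl-5-[(3S,9R,9aS)-9-{(1R)-1-[(2R,4S)-4-methyl-5-oxooxolan-2-yl]propyl}octahydro-1H-pyrrolo[1,2-a]azepin-3-yl]oxolan-2-one | CC[C@H]([C@H]1CCCCN2[C@H]1CC[C@H]2[C@@H]1C[C@H](C)C(=O)O1)[C@H]1C[C@H](C)C(=O)O1 | target

**Step count**
Total: 28 steps. Longest linear sequence: 22 steps (steps 2–21, then 27 and 28, from propanal and nitromethane). The zinc-reagent branch is steps 22–26.

**Steps most likely to fail, with fallbacks**

Risk at step 6 (ozonolytic Nef next to the C-10 centre). If epimerisation or over-oxidation occurs, the aldehyde is reached through the acid instead. Setting out from 9, NaNO2/AcOH in DMSO at 35 °C converts the primary nitro group into (2R,3R)-7-chloro-3-(1,3-dioxolan-2-yl)-2-ethylheptanoic acid F1. BH3·SMe2 in THF reduces this to (2R,3R)-7-chloro-3-(1,3-dioxolan-2-yl)-2-ethylheptan-1-ol F2. Dess–Martin periodinane buffered with NaHCO3 oxidises F2 to the aldehyde, and the route is rejoined at 11.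

Risk at step 19 (SN2 by a weakly nucleophilic α-amino ester at a hindered secondary mesylate, then seven-ring N-alkylation). If elimination or slow closure dominates, the pyrrolidine is closed by a redox-dehydrative route instead. Setting out from 29, CF3CO2H removes the Boc group and 2,4-dinitrobenzenesulfonyl chloride/2,6-lutidine gives methyl (2S,5R,6R)-10-chloro-2-{[(2,4-dinitrophenyl)sulfonyl]amino}-5-hydroxy-6-{(1R)-1-[(2R,4S)-4-methyl-5-oxooxolan-2-yl]propyl}decanoate F3. PPh3/DIAD (intramolecular Fukuyama–Mitsunobu alkylation, inversion at C-9a) closes it to methyl (2S,5S)-5-{(5R,6R)-1-chloro-6-[(2R,4S)-4-methyl-5-oxooxolan-2-yl]octan-5-yl}-1-[(2,4-dinitrophenyl)sulfonyl]pyrrolidine-2-carboxylate F4. n-PrNH2 in CH2Cl2 at rt removes the sulfonyl group without a thiolate (which would attack the chloride) and gives 32, now isolated. Heating 32 with K2CO3 and NaI in dilute MeCN at 80 °C closes ring A, and the route is rejoined at 33.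

Risk at step 27 (Fukuyama coupling on an α-amino thioester that can epimerise at C-3, followed by a substrate-controlled reduction). If the ketone cannot be made or reduced cleanly, ring D is built from the aldehyde instead. Setting out from 37, Et3SiH with Pd/C in acetone (Fukuyama reduction) gives (3S,9R,9aS)-9-{(1R)-1-[(2R,4S)-4-methyl-5-oxooxolan-2-yl]propyl}octahydro-1H-pyrrolo[1,2-a]azepine-3-carbaldehyde F5. Zn-mediated Barbier addition of ethyl 2-(bromomethyl)acrylate in THF/aq. NH4Cl, through the N,O-chelated aldehyde, gives ethyl (4S)-4-hydroxy-2-methylidene-4-[(3S,9R,9aS)-9-{(1R)-1-[(2R,4S)-4-methyl-5-oxooxolan-2-yl]propyl}octahydro-1H-pyrrolo[1,2-a]azepin-3-yl]butanoate F6. With PPTS this closes to (3S,5R)-3-methyl-5-{(1R)-1-[(3S,9R,9aS)-3-[(2S)-4-methylidene-5-oxooxolan-2-yl]octahydro-1H-pyrrolo[1,2-a]azepin-9-yl]propyl}oxolan-2-one F7. Hydrogenation over Rh/Al2O3 in EtOAc adds hydrogen from the face opposite the C-18 substituent and gives the cis-methyl lactone, rejoining the route at 49. This fallback relies on chelation control at C-18 and on cis-selective hydrogenation, both less secure than the main route.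

**Further compounds**
F1 | step 6 | (2R,3R)-7-chloro-3-(1,3-dioxolan-2-yl)-2-ethylheptanoic acid | CC[C@H]([C@H](C1OCCO1)CCCCCl)C(=O)O
F2 | step 6 | (2R,3R)-7-chloro-3-(1,3-dioxolan-2-yl)-2-ethylheptan-1-ol | CC[C@H]([C@H](C1OCCO1)CCCCCl)CO
F3 | step 19 | methyl (2S,5R,6R)-10-chloro-2-{[(2,4-dinitrophenyl)sulfonyl]amino}-5-hydroxy-6-{(1R)-1-[(2R,4S)-4-methyl-5-oxooxolan-2-yl]propyl}decanoate | CC[C@H]([C@H]([C@H](O)CC[C@H](NS(=O)(=O)c1ccc(cc1[N+](=O)[O-])[N+](=O)[O-])C(=O)OC)CCCCCl)[C@H]1C[C@H](C)C(=O)O1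
F4 | step 19 | methyl (2S,5S)-5-{(5R,6R)-1-chloro-6-[(2R,4S)-4-methyl-5-oxooxolan-2-yl]octan-5-yl}-1-[(2,4-dinitrophenyl)sulfonyl]pyrrolidine-2-carboxylate | CC[C@H]([C@H]([C@@H]1CC[C@H](N1S(=O)(=O)c1ccc(cc1[N+](=O)[O-])[N+](=O)[O-])C(=O)OC)CCCCCl)[C@H]1C[C@H](C)C(=O)O1
F5 | step 27 | (3S,9R,9aS)-9-{(1R)-1-[(2R,4S)-4-methyl-5-oxooxolan-2-yl]propyl}octahydro-1H-pyrrolo[1,2-a]azepine-3-carbaldehyde | CC[C@H]([C@H]1CCCCN2[C@H]1CC[C@H]2C=O)[C@H]1C[C@H](C)C(=O)O1
F6 | step 27 | ethyl (4S)-4-hydroxy-2-methylidene-4-[(3S,9R,9aS)-9-{(1R)-1-[(2R,4S)-4-methyl-5-oxooxolan-2-yl]propyl}octahydro-1H-pyrrolo[1,2-a]azepin-3-yl]butanoate | CC[C@H]([C@H]1CCCCN2[C@H]1CC[C@H]2[C@@H](O)CC(=C)C(=O)OCC)[C@H]1C[C@H](C)C(=O)O1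
F7 | step 27 | (3S,5R)-3-methyl-5-{(1R)-1-[(3S,9R,9aS)-3-[(2S)-4-methylidene-5-oxooxolan-2-yl]octahydro-1H-pyrrolo[1,2-a]azepin-9-yl]propyl}oxolan-2-one | CC[C@H]([C@H]1CCCCN2[C@H]1CC[C@H]2[C@@H]1CC(=C)C(=O)O1)[C@H]1C[C@H](C)C(=O)O1
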